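A small charge of substrate, as in north-east, still stands at 0.00500 M in the flask, which is more than the solubility of the coupling partner, 1.4 mM. So in north-east the substrate is the limiting reagent by charge, less than the solid reagent at 0.0500 M, yet what meets it in solution is the dissolved coupling partner, and we write the balance of that.

| flask | substrate | solid reagent | time | remark |
|---|---|---|---|---|
| north-east | 0.010 M (fed, over 8.0 s) | 0.0500 M | 10 min | the fed solution adds 1.0 times the starting volume |
| north | 0.020 M (fed, over 8.0 s) | 0.0500 M | 10 min | the fed solution adds 1.0 times the starting volume |
| south-west | 0.040 M (fed, over 8.0 s) | 0.0500 M | 10 min | the fed solution adds 1.0 times the starting volume |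
| west | 0.080 M (fed, over 8.0 s) | 0.0500 M | 10 min | the fed solution adds 1.0 times the starting volume |

    substrate + coupling partner ⇌ isomer of the product (K1 = 1860 M⁻¹, k1 = 0.194 M⁻¹ s⁻¹)
    solid reagent ⇌ coupling partner, rate k2*(cs2 - [coupling partner]) while solid is left; crystals form when [coupling partner] > cs2 (cs2 = 1.4 mM, k2 = 0.0104 s⁻¹)
    substrate + coupling partner ⇌ target (K3 = 64 M⁻¹, k3 = 0.515 M⁻¹ s⁻¹)
    substrate + target → side product (k4 = 0.481 M⁻¹ s⁻¹)

1. [target] at the end for north-east, north, south-west, west, in this order
2. the course of these numbers from the first flask to the last (hardly changes / falls all the way / rises, then falls / rises all the way / falls, then rises)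

- in percentages every species weighs as the substrate in it: one side product counts as two
- charges are per starting volume, the dose included; the dosed solution carries all of it
- as a solid, counted per litre of solution: solid reagent
- at the start none of the solid reagent is in solution
- "hardly changes" means that all values lie within two and a half points (for a concentration: within two and a half percent of the largest)
- run time (north-east): 10 min

Let s be the substrate in the flask, B the dissolved coupling partner and P the target. Let f, i and l be the rate constants that form target, form isomer and lose target to side product. K is the equilibrium constant of target, d the dissolution coefficient and S the solubility. The feed of 8.0 s is shorter than the dissolution time of 1.60 min, so we treat the substrate as present at once in the enlarged volume. The isomer falls back at 1.04 × 10⁻⁴ s⁻¹, far slower than the dissolution coefficient, so we drop that return.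

Target falls back within 2.07 min, shorter than the run, and the dissolution time is shorter than the run too, so we use a steady state for target and coupling partner alike. For target, f s B = (f/K + l s) P. For the coupling partner, d (S − B) = i s B + l s P. Eliminating B gives S/P = 1/(K s) + a + b s, where a = l/f + i/(d K) = 1.23 and b = (l/d)(1 + i/f) = 63.7 M⁻¹.

Drawn against s, the curve of P starts with slope K S, which is 0.0896. It bends where the first and last terms are equal, at the best standing substrate level s*, the square root of 1/(K b), which is 0.0157 M. There it tops out at 4.35 × 10⁻⁴ M, and beyond that it falls as S/(b s). As a charge, s* is 0.0313 M, above north's charge and below south-west's.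

Counting the whole charge as still present, our row is 3.00 × 10⁻⁴ M, 4.09 × 10⁻⁴ M, 4.27 × 10⁻⁴ M and 3.36 × 10⁻⁴ M. The charge for s* lies well inside the range of the flasks, so the course we commit to is this: rises, then falls.

The forecast gives 2.500 × 10⁻⁴ M, 3.600 × 10⁻⁴ M, 4.300 × 10⁻⁴ M and 3.800 × 10⁻⁴ M, so its course rises, then falls, with “the peak falls near the third flask”. Our north-east value stands higher than the forecast's, but our course is the same.

The simulation gives 2.52 × 10⁻⁴ M, 3.68 × 10⁻⁴ M, 4.29 × 10⁻⁴ M and 3.72 × 10⁻⁴ M, so the row rises, then falls. At the end, substrate stands at 75.7 % of its charge in north-east, 74.3 % in south-west and 78.8 % in west. Held against s*, north-east stands at 0.242 of it, on the rising side, and west at twice s*, on the falling side. Dividing the charge for s* by south-west's remainder gives 0.0422 M, and the row turns at a substrate charge of 0.041 M.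

All constants come from no measurement; the rest is arithmetic.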